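## The problem

Grevirobstol B (23) is a 22-membered macrocycle in which two phenolic rings are joined twice: by a diaryl ether oxygen and by an unbranched, unfunctionalised sixteen-carbon chain running from C1' on ring A to C16' on ring B. Ring A is bridged meta (OH, O-aryl and C1' in a 1,3,5 pattern). Ring B is bridged ortho (aryloxy at C1, hydroxyls at C2 and C4, chain at C6), so its ether oxygen is flanked by an oxygen substituent and by the chain. There is no stereocentre, so nothing has to be set or relayed; the only stereochemical element that appears on the way is an alkene geometry that is erased again. Three tasks remain: closing a large ring although the saturated chain offers no functional group, building the crowded, unsymmetrical diaryl ether with the ring B substituents correctly placed, and carrying three phenols through the sequence. The free phenols are acidic and nucleophilic, and the 1,2,4-trioxygenated ring B is easily attacked by ozone, halogenating agents and excess peracid, so the oxygens travel as methyl ethers and each oxidant is chosen with ring B in mind. The enabling feature is C1', a benzylic methylene on ring A that sits meta to both ring A oxygens: a bromide there is easy to make and not prone to ionise, and a sulfonyl carbanion there gains extra stabilisation from the ring. A sulfur atom placed between C1' and C2' therefore gives a 23-membered ring that can be closed by carbon–sulfur substitution and later contracted with loss of SO2.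

## Retrosynthesis

**End game, 23 ⇐ 22 ⇐ 21.** The three O–CH3 bonds are cut first, leading from 23 to the trimethyl ether 22. Methyl ethers are preferred to benzyl or silyl ethers because they survive copper catalysis, hydride, hydroxide on alumina and hydrogenation, and fall together in one Lewis-acid step. The C1'–C2' single bond of 22 is then traced to the double bond of 21. The forward reaction only has to saturate a styrene-type alkene of either geometry.

**Key disconnection, 21 ⇐ 18.** The C1'=C2' bond is opened by re-inserting SO2 between the two carbons (Ramberg–Bäcklund transform), giving the 23-membered benzylic sulfone 18. Against a direct end-to-end C–C closure (metathesis, alkylation), this cut moves the difficult event, macrocyclisation, onto a carbon–sulfur bond and leaves the C–C bond formation unimolecular. It is placed at C1'/C2' and nowhere else along the chain because only there is one α-position benzylic, which directs the halogenation that triggers the contraction. The forward step needs a single halogenation at C1' and tolerance of aryl ethers.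

**Carbon–sulfur bonds, 18 ⇐ 16 ⇐ 14.** Sulfone 18 comes from sulfide 16 by oxidation. Both C–S bonds of 16 are cut to sulfide ion and the dibromide 14, the first substitution passing through thiolate 15. The precursor is acyclic, and its two electrophilic ends differ usefully: the benzylic bromide reacts first, and the ring then closes at the primary bromide. The forward reaction asks for high dilution and little else.

**Functional group changes, 14 ⇐ 13 ⇐ 12 ⇐ 10.** The two bromides are traced to diol 13, the diol to aldehyde ester 12 (one hydride step reduces both carbonyls), and 12 to the terminal alkene 10 by a one-carbon oxidative cleavage through diol 11. A C16 alkenyl chain is accepted as precursor of the C15 arm because the symmetrical C16 diene 4 is a catalogue compound, whereas a differentiated C15 building block is not. Osmium-catalysed cleavage is preferred to ozonolysis so that ring B is not exposed to ozone.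

**Diaryl ether, 10 ⇐ 8 + 9.** The aryl–O bond on ring A is cut, giving phenol 8 and aryl bromide 9. Cutting here, before the alkene is cleaved, lets the copper-catalysed coupling run on a substrate with a single hydroxyl group and an inert alkene. The alternative of leaving this bond as the macrocyclisation step would put the most hindered coupling of the route under high dilution. The ester of 9 carries C1' at the right oxidation level and mildly activates the bromide.

**Ring B oxygen and chain, 8 ⇐ 6 ⇐ 3 + 4.** The phenolic oxygen of 8 is traced to the formyl group of 6 (Dakin transform, via formate 7), and the aryl–C16' bond to aryl bromide 3 and the borane 5 made from diene 4. The chain is coupled at the aldehyde stage because the ortho formyl group activates the bromide for oxidative addition, while a bromophenoxide would be deactivated. The Dakin step must then spare a terminal alkene, which peroxide under acid catalysis (no peracid) allows.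

**Ring B core, 3 ⇐ 1.** The formyl group is removed to give 1. Formylation is known to occur para to one methoxy group and ortho to the bromine, which places oxygen, bromine and the two methoxy groups exactly as ring B requires.

## Roads not taken

Alternative 1: Ring B would be built, not bought. The cut is the C4–C5 bond of ring B. Cyclobutenone A1 carries an alkenyl group and a methoxymethyl-protected oxygen on one carbon and an isopropoxy group on the next. Heated in toluene or xylene, it should open (4π) to a dienylketene, close (6π) and tautomerise to phenol A2, with the C16 chain and a chlorinated ring A already attached.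
- Merits: the substitution pattern of ring B is fixed by construction and does not depend on the orientation of an aromatic substitution. The three ring B oxygens emerge in three different states, so the C1 oxygen can be unveiled alone.
- Weak points: all three phenols end up free, so the differentiation buys little. The chosen plan singles out the C1 oxygen at no cost, since the Dakin step makes it the only free hydroxyl of 8. The key step does not address the macrocycle, which would have to close by intramolecular coupling of a di-ortho-substituted phenol with an unactivated aryl chloride at high dilution, the most demanding kind of C–O coupling. A1 is itself laborious, since it calls for an unsymmetrically substituted four-membered ring and a long-chain alkenylmetal nucleophile, and the end game needs three different deprotections.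
- Comparison: Alternative 1 is better in regiochemical certainty. The chosen plan sets against it a ring B reached in three steps by reactions of known orientation, ring closure through the most forgiving bond (C–S), and a clearly shorter sequence.

Alternative 2: Ring A itself would be cut and the macrocycle closed in the same event. Precursor A3 holds a 3-alkylcyclobutenone at one chain end and an aryl ethynyl ether on ring B at the other. On heating in dilute toluene the cyclobutenone should open to a vinylketene that adds across the ynol ether. The adduct would then open and reclose (4π, then 6π) to phenol A4, forming ring A and the 22-membered ring together.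
- Merits: this is the most convergent plan. Three C–C bonds, an aromatic ring with its free hydroxyl correctly placed and the large ring arise in one metal-free step. The ether oxygen is installed earlier on a simple alkyne, so no hindered Ullmann coupling is needed. After the key step only a twofold demethylation remains, one step fewer than here.
- Weak points: the ketene–alkyne cycloaddition is the bimolecular link of the cascade and would have to close a 22-membered ring without conformational help. At the required dilution the reversibly formed vinylketene has time to dimerise or decay, and such annulations are normally run intermolecularly with excess alkyne. The ynol ether of a 2,6-disubstituted, electron-rich phenol is laborious to make and sensitive to heat, acid and water.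
- Comparison: Alternative 2 is more elegant and potentially shorter, but its decisive step has no close analogy at this ring size. The chosen plan relies on a thiolate macrocyclisation and a unimolecular contraction, both with direct analogy in cyclophane synthesis.

Alternative 3: This road keeps a one-atom linchpin but uses carbon in place of sulfur. The linchpin reagent tosylmethyl isocyanide A5 would be alkylated twice under high dilution (NaH, DMSO/Et2O), first by the ring B benzylic bromide and then intramolecularly by the C14' bromide of dibromide A6. Acid hydrolysis would give the 22-membered ketone A7 with C14'–C15' and C15'–C16' formed.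
- Merits: the linchpin atom stays as a skeletal carbon, so nothing is expelled. The reagent is cheap, the method is established for cyclophane ketones, and no halocarbon such as CBr2F2 is needed. The step count is about level with the chosen plan.
- Weak points: the benzylic carbon must now sit on ring B next to the ether oxygen, so ring B cannot come from the simple formylation–Dakin logic, and ring A needs a C14 ω-bromoalkyl arm. The ring-closing second alkylation requires a hindered, fully substituted carbanion to attack an unactivated primary bromide. It is slower than a thiolate substitution and competes with oligomer formation and loss of sulfinate. The C15' carbonyl must then be removed by hydrazone reduction or dithioketal desulfurisation, harsher than the room-temperature hydrogenation used here.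
- Comparison: Alternative 3 is as good in length and better in atom economy at the linchpin. The chosen plan answers with a softer, faster nucleophile in the macrocyclisation, benzylic activation exactly where the ring contracts, and milder removal of the residual functionality.

Key step: step 10

## Route

Assumption: the chain carbons are numbered C1' (on ring A) to C16' (on ring B); hexadeca-1,15-diene (4) is taken as a catalogue compound and used in excess.

Step 1
Reactants: 1 1-bromo-3,5-dimethoxybenzene
Product: 3 2-bromo-4,6-dimethoxybenzaldehyde, via aryl iminium chloride 2 (not isolated)
Conditions: POCl3, DMF, 0 to 90 °C; then H2O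
Reagents that add atoms: N,N-dimethylformamide CN(C)C=O (formyl carbon); water O (carbonyl oxygen)
Why: Vilsmeier–Haack formylation; the chloroiminium electrophile should attack the position para to one methoxy group and ortho to the other (next to bromine), which is activated and less crowded than the site between the two methoxy groups, and hydrolysis of iminium 2 gives the aldehyde.

Step 2
Reactants: 3 2-bromo-4,6-dimethoxybenzaldehyde; 4 hexadeca-1,15-diene
Product: 6 2-(hexadec-15-en-1-yl)-4,6-dimethoxybenzaldehyde, via 9-(hexadec-15-en-1-yl)-9-borabicyclo[3.3.1]nonane 5 (not isolated)
Conditions: 4 (3 equiv per boron), 9-BBN, THF, 0 °C to rt; then 3, Pd(dppf)Cl2 (5 mol%), aq. K3PO4, DMF, 60 °C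
Reagents that add atoms: none
Why: Anti-Markovnikov hydroboration of one terminal alkene (excess diene favours the mono-adduct and leaves no B–H to reduce the aldehyde), then B-alkyl Suzuki–Miyaura coupling. The ortho formyl group activates the C–Br bond for oxidative addition to zerovalent palladium, and the bidentate dppf ligand disfavours β-hydride elimination.

Step 3
Reactants: 6 2-(hexadec-15-en-1-yl)-4,6-dimethoxybenzaldehyde
Product: 8 2-(hexadec-15-en-1-yl)-4,6-dimethoxyphenol, via aryl formate 7 (not isolated)
Conditions: 35% aq. H2O2, H2SO4 (cat.), MeOH, rt
Reagents that add atoms: hydrogen peroxide OO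
Why: Acid-catalysed Dakin oxidation; the peroxide adduct of the aldehyde rearranges with migration of the very electron-rich aryl group, and formate 7 is methanolysed in the same flask. No peracid is present, so the isolated terminal alkene should remain untouched.

Step 4
Reactants: 8 2-(hexadec-15-en-1-yl)-4,6-dimethoxyphenol; 9 methyl 3-bromo-5-methoxybenzoate
Product: 10 methyl 3-[2-(hexadec-15-en-1-yl)-4,6-dimethoxyphenoxy]-5-methoxybenzoate
Conditions: CuI (10 mol%), picolinic acid (20 mol%), K3PO4, DMSO, 90 °C, argon
Reagents that add atoms: none
Why: Ullmann-type diaryl ether synthesis; the CuI/picolinic acid system is the one suited to di-ortho-substituted phenols, and the ester makes the aryl bromide slightly electron-poor. The phenol is the only hydroxyl group present, and the alkene and ester are inert to phosphate base.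

Step 5
Reactants: 10 methyl 3-[2-(hexadec-15-en-1-yl)-4,6-dimethoxyphenoxy]-5-methoxybenzoate
Product: 12 methyl 3-[2,4-dimethoxy-6-(15-oxopentadecyl)phenoxy]-5-methoxybenzoate, via terminal 1,2-diol 11 (not isolated)
Conditions: OsO4 (2 mol%), NaIO4, 2,6-lutidine, dioxane/H2O, rt
Reagents that add atoms: osmium tetroxide O=[Os](=O)(=O)=O (catalytic oxygen carrier); sodium periodate [Na+].[O-]I(=O)(=O)=O (terminal oxidant)
Why: Lemieux–Johnson oxidative cleavage; OsO4 dihydroxylates only the isolated alkene and leaves the electron-rich arenes alone (which ozone might not), and periodate cleaves diol 11 and regenerates the catalyst. The loss of the terminal carbon turns the C16 alkenyl chain into the C15 arm.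

Step 6
Reactants: 12 methyl 3-[2,4-dimethoxy-6-(15-oxopentadecyl)phenoxy]-5-methoxybenzoate
Product: 13 15-{2-[3-(hydroxymethyl)-5-methoxyphenoxy]-3,5-dimethoxyphenyl}pentadecan-1-ol
Conditions: LiAlH4, THF, 0 °C; then aqueous work-up
Reagents that add atoms: none
Why: Hydride reduction of the aldehyde and the aryl ester in one operation; nothing else in 12 is reducible by LiAlH4.

Step 7
Reactants: 13 15-{2-[3-(hydroxymethyl)-5-methoxyphenoxy]-3,5-dimethoxyphenyl}pentadecan-1-ol
Product: 14 1-(bromomethyl)-3-[2-(15-bromopentadecyl)-4,6-dimethoxyphenoxy]-5-methoxybenzene
Conditions: CBr4, PPh3, CH2Cl2, 0 °C to rt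
Reagents that add atoms: carbon tetrabromide BrC(Br)(Br)Br
Why: Appel reaction at both primary hydroxyl groups under neutral conditions that spare the aryl ethers. The C1' bromide is meta to both ring A oxygens and so should be stable to handling.

Step 8
Reactants: 14 1-(bromomethyl)-3-[2-(15-bromopentadecyl)-4,6-dimethoxyphenoxy]-5-methoxybenzene
Product: 16 23-membered cyclic benzyl alkyl sulfide (ring A–C1'H2–S–(CH2)15–ring B; trimethyl ether), via sodium bromo thiolate 15 (not isolated)
Conditions: Na2S·9H2O (1.5 equiv), EtOH/THF, 60 °C, slow addition of 14 (final ca. 1 mM)
Reagents that add atoms: sodium sulfide (as nonahydrate) [Na+].[Na+].[S-2]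
Why: Twofold nucleophilic substitution by sulfide, as used for thiacyclophanes; the benzylic bromide reacts first to give thiolate 15, which closes the 23-membered ring at the primary C2' bromide. Slow addition to dilute sulfide keeps the concentration of free benzylic bromide low.

Step 9
Reactants: 16 23-membered cyclic benzyl alkyl sulfide
Product: 18 23-membered benzylic sulfone (S,S-dioxide of 16), via cyclic sulfoxide 17 (not isolated)
Conditions: mCPBA (2.2 equiv), CH2Cl2, 0 °C to rt
Reagents that add atoms: mCPBA OOC(=O)c1cccc(Cl)c1
Why: Stepwise sulfur oxidation through the sulfoxide; sulfur is far more nucleophilic toward the peracid than either arene, so a slight excess at low temperature should leave ring B intact.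

Step 10
Reactants: 18 23-membered benzylic sulfone
Product: 21 (E)-1',2'-dehydrogrevirobstol B trimethyl ether, via α-bromo sulfone 19 (not isolated), via trans-episulfone 20 (not isolated)
Conditions: CBr2F2, KOH–Al2O3, t-BuOH/CH2Cl2, 0 °C to rt
Reagents that add atoms: none
Why: Ramberg–Bäcklund rearrangement in its one-flask halogenative form; the closest known type is the contraction of benzylic thiacyclophane dioxides and other macrocyclic sulfones to cyclophane alkenes. KOH on alumina deprotonates 18 at C1', whose hydrogens are acidified by both the sulfonyl group and ring A, and the carbanion takes a bromine from CBr2F2 to give α-bromo sulfone 19. Deprotonation at the other α-carbon, C2', and intramolecular displacement of bromide (3-exo-tet) close episulfone 20, which loses SO2 cheletropically and leaves the C1'=C2' double bond. The 22-membered ring is thus not closed end to end but arises by one-atom contraction of the preformed 23-membered ring, a unimolecular event that needs no dilution. No stereocentre remains; the E geometry drawn follows from the trans episulfone favoured under equilibrating basic conditions, and either isomer is acceptable because step 11 saturates the bond. The selectivity required is a single halogenation at C1' and none at C2' or on the arenes; the large acidity gap between the benzylic and the purely aliphatic α-position secures the site, and a mild bromine donor with a solid-supported base should limit a second bromination and avoid the dihalocarbene additions known with CCl4. The methyl ethers and the diaryl ether are inert to hydroxide at room temperature.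

Step 11
Reactants: 21 (E)-1',2'-dehydrogrevirobstol B trimethyl ether
Product: 22 grevirobstol B trimethyl ether
Conditions: H2 (1 atm), Pd/C, EtOAc, rt
Reagents that add atoms: none
Why: Heterogeneous hydrogenation of a disubstituted styrene-type alkene; both alkene geometries converge on 22, and aryl methyl ethers and the diaryl ether are not hydrogenolysed under these conditions.

Step 12
Reactants: 22 grevirobstol B trimethyl ether
Product: 23 grevirobstol B
Conditions: BBr3, CH2Cl2, −78 °C to rt; then H2O
Reagents that add atoms: none
Why: Lewis-acid demethylation; bromide attacks the methyl carbon of each boron-complexed aryl methyl ether, whereas the diaryl ether offers no sp3 carbon and should survive.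

## Compound list

1 | 1-bromo-3,5-dimethoxybenzene | COc1cc(Br)cc(OC)c1 | starting material
2 | N-[(2-bromo-4,6-dimethoxyphenyl)methylidene]-N-methylmethanaminium chloride | C[N+](C)=Cc1c(Br)cc(OC)cc1OC.[Cl-] | intermediate
3 | 2-bromo-4,6-dimethoxybenzaldehyde | O=Cc1c(Br)cc(OC)cc1OC | intermediate
4 | hexadeca-1,15-diene | C=CCCCCCCCCCCCCCC=C | starting material
5 | 9-(hexadec-15-en-1-yl)-9-borabicyclo[3.3.1]nonane | C=CCCCCCCCCCCCCCCB1C2CCCC1CCC2 | intermediate
6 | 2-(hexadec-15-en-1-yl)-4,6-dimethoxybenzaldehyde | O=Cc1c(CCCCCCCCCCCCCCC=C)cc(OC)cc1OC | intermediate
7 | 2-(hexadec-15-en-1-yl)-4,6-dimethoxyphenyl formate | O=COc1c(CCCCCCCCCCCCCCC=C)cc(OC)cc1OC | intermediate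
8 | 2-(hexadec-15-en-1-yl)-4,6-dimethoxyphenol | Oc1c(CCCCCCCCCCCCCCC=C)cc(OC)cc1OC | intermediate
9 | methyl 3-bromo-5-methoxybenzoate | COC(=O)c1cc(Br)cc(OC)c1 | starting material
10 | methyl 3-[2-(hexadec-15-en-1-yl)-4,6-dimethoxyphenoxy]-5-methoxybenzoate | COC(=O)c1cc(OC)cc(Oc2c(CCCCCCCCCCCCCCC=C)cc(OC)cc2OC)c1 | intermediate
11 | methyl 3-[2-(15,16-dihydroxyhexadecyl)-4,6-dimethoxyphenoxy]-5-methoxybenzoate (racemic) | COC(=O)c1cc(OC)cc(Oc2c(CCCCCCCCCCCCCCC(O)CO)cc(OC)cc2OC)c1 | intermediate
12 | methyl 3-[2,4-dimethoxy-6-(15-oxopentadecyl)phenoxy]-5-methoxybenzoate | COC(=O)c1cc(OC)cc(Oc2c(CCCCCCCCCCCCCCC=O)cc(OC)cc2OC)c1 | intermediate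
13 | 15-{2-[3-(hydroxymethyl)-5-methoxyphenoxy]-3,5-dimethoxyphenyl}pentadecan-1-ol | OCc1cc(OC)cc(Oc2c(CCCCCCCCCCCCCCCO)cc(OC)cc2OC)c1 | intermediate
14 | 1-(bromomethyl)-3-[2-(15-bromopentadecyl)-4,6-dimethoxyphenoxy]-5-methoxybenzene | BrCc1cc(OC)cc(Oc2c(CCCCCCCCCCCCCCCBr)cc(OC)cc2OC)c1 | intermediate
15 | sodium {3-[2-(15-bromopentadecyl)-4,6-dimethoxyphenoxy]-5-methoxyphenyl}methanethiolate | [Na+].[S-]Cc1cc(OC)cc(Oc2c(CCCCCCCCCCCCCCCBr)cc(OC)cc2OC)c1 | intermediate
16 | 23-membered cyclic benzyl alkyl sulfide: ring A–C1'H2–S–(CH2)15–ring B, rings joined by the diaryl ether, three OMe groups | COc1cc2cc(c1)Oc1c(OC)cc(OC)cc1CCCCCCCCCCCCCCCSC2 | intermediate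
17 | S-oxide of 16 (cyclic sulfoxide, racemic at sulfur) | COc1cc2cc(c1)Oc1c(OC)cc(OC)cc1CCCCCCCCCCCCCCCS(=O)C2 | intermediate
18 | S,S-dioxide of 16 (23-membered benzylic sulfone) | COc1cc2cc(c1)Oc1c(OC)cc(OC)cc1CCCCCCCCCCCCCCCS(=O)(=O)C2 | intermediate
19 | 1'-bromo derivative of sulfone 18 (α-bromo sulfone, racemic) | COc1cc2cc(c1)Oc1c(OC)cc(OC)cc1CCCCCCCCCCCCCCCS(=O)(=O)C2Br | intermediate
20 | trans-episulfone: thiirane 1,1-dioxide spanning C1' and C2' of the 22-membered ring (racemic, one enantiomer drawn) | COc1cc2cc(c1)Oc1c(OC)cc(OC)cc1CCCCCCCCCCCCCC[C@H]1[C@H]2S1(=O)=O | intermediate
21 | (E)-1',2'-dehydrogrevirobstol B trimethyl ether | COc1cc(/C=C/CCCCCCCC2)cc(c1)Oc1c(OC)cc(OC)cc1CCCCCC2 | intermediate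
22 | grevirobstol B trimethyl ether | COc1cc2cc(c1)Oc1c(OC)cc(OC)cc1CCCCCCCCCCCCCCCC2 | intermediate
23 | grevirobstol B | Oc1cc2cc(c1)Oc1c(O)cc(O)cc1CCCCCCCCCCCCCCCC2 | target

## Step count and risks

Total step count: 12. Longest linear sequence: 12 steps (1 to 23); 4 and 9 enter as purchased.

**Step 10 (key step).** The most likely failure is over-halogenation: the remaining C1' hydrogen of 19 is the most acidic in the molecule, so a second bromination can compete with the slower deprotonation at the unactivated C2' that is needed for ring closure. This would divert material to vinyl halide and ring-opened products. Carbene side reactions of the spent halogen donor with the new alkene are a lesser concern. Fallback: a two-stage, classical Ramberg–Bäcklund sequence that fixes the halogen before the sulfone exists. It sets out from sulfide 16, which is chlorinated with N-chlorosuccinimide at the benzylic position to the 1'-chloro sulfide F1. This is oxidised without purification with mCPBA to the 1'-chloro sulfone F2. Treatment with KOC(CH3)3 in THF then closes episulfone 20, which loses SO2, and the sequence rejoins the route at 21.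

**Step 8.** Intermolecular substitution is the main danger: thiolate 15 reacts much faster with the benzylic bromide of a second molecule than with its own unactivated C2' bromide, so chain growth competes with closure of the 23-membered ring. Excess sulfide can also cap the C2' end as a thiol. Fallback: separate the two substitutions. Starting from 14, one equivalent of KSC(O)CH3 in DMF at 0 °C should displace only the benzylic bromide and give S-{3-[2-(15-bromopentadecyl)-4,6-dimethoxyphenoxy]-5-methoxybenzyl} ethanethioate F3. One equivalent of NaOCH3 in degassed MeOH/THF at high dilution then releases thiolate 15 when no benzylic bromide is left to compete, and ring closure returns to the route at 16.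

**Step 4.** The di-ortho-substituted, electron-rich phenoxide may couple slowly, which gives time for oxidative degradation of the phenol and for hydrolysis of the methyl ester. Fallback: an oxidative Chan–Lam coupling, which reverses the polarity of the ring A partner and runs at room temperature under weakly basic conditions. From 8 and commercial [3-methoxy-5-(methoxycarbonyl)phenyl]boronic acid with Cu(OAc)2 (divalent copper, reoxidised by air), pyridine and molecular sieves in CH2Cl2, it rejoins the route at 10 without a new intermediate.

**Step 3.** The product is a para-methoxyphenol and may be oxidised further to a quinone by excess peroxide; hydride migration in place of aryl migration would give the benzoic acid. Fallback: invert the order of oxidation and coupling. Starting from 3, Baeyer–Villiger oxidation with mCPBA gives 2-bromo-4,6-dimethoxyphenyl formate F4, and methanolysis with catalytic K2CO3 in MeOH gives 2-bromo-4,6-dimethoxyphenol F5. B-alkyl Suzuki–Miyaura coupling of F5 with borane 5 (Pd(OAc)2, SPhos, K3PO4, THF/H2O) returns to the route at 8, the alkene never meeting an oxidant.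

**Step 2.** Double hydroboration of the diene is statistical and gives a bis-borane that couples twice and wastes aryl bromide; protodeboronation, β-hydride elimination or aldehyde reduction by residual B–H would lower the yield further. Fallback: use an isolable boron partner. Starting from 4, hydroboration with pinacolborane catalysed by [Ir(cod)Cl]2 and bis(diphenylphosphino)methane gives 2-(hexadec-15-en-1-yl)-4,4,5,5-tetramethyl-1,3,2-dioxaborolane F6. It is purified free of diene and bis-adduct and coupled with 3 (Pd(OAc)2, RuPhos, K3PO4, toluene/H2O, 90 °C), rejoining the route at 6.

## Further compounds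

F1 | step 10 | 1'-chloro derivative of cyclic sulfide 16 (α-chloro sulfide, racemic) | COc1cc2cc(c1)Oc1c(OC)cc(OC)cc1CCCCCCCCCCCCCCCSC2Cl
F2 | step 10 | 1'-chloro derivative of cyclic sulfone 18 (α-chloro sulfone, racemic) | COc1cc2cc(c1)Oc1c(OC)cc(OC)cc1CCCCCCCCCCCCCCCS(=O)(=O)C2Cl
F3 | step 8 | S-{3-[2-(15-bromopentadecyl)-4,6-dimethoxyphenoxy]-5-methoxybenzyl} ethanethioate | CC(=O)SCc1cc(OC)cc(Oc2c(CCCCCCCCCCCCCCCBr)cc(OC)cc2OC)c1
F0 | step 4 | none | none
F4 | step 3 | 2-bromo-4,6-dimethoxyphenyl formate | O=COc1c(Br)cc(OC)cc1OC
F5 | step 3 | 2-bromo-4,6-dimethoxyphenol | Oc1c(Br)cc(OC)cc1OC
F6 | step 2 | 2-(hexadec-15-en-1-yl)-4,4,5,5-tetramethyl-1,3,2-dioxaborolane | C=CCCCCCCCCCCCCCCB1OC(C)(C)C(C)(C)O1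
A1 | alternative 1 | 4-[18-(3-chloro-5-methoxyphenyl)octadec-1-en-2-yl]-3-isopropoxy-4-(methoxymethoxy)cyclobut-2-en-1-one (racemic) | O=C1C=C(OC(C)C)C1(OCOC)C(=C)CCCCCCCCCCCCCCCCc1cc(Cl)cc(OC)c1
A2 | alternative 1 | 3-[16-(3-chloro-5-methoxyphenyl)hexadecyl]-5-isopropoxy-4-(methoxymethoxy)phenol | COCOc1c(OC(C)C)cc(O)cc1CCCCCCCCCCCCCCCCc1cc(Cl)cc(OC)c1
A3 | alternative 2 | 3-{16-[2-(ethynyloxy)-3,5-dimethoxyphenyl]hexadecyl}cyclobut-2-en-1-one | O=C1C=C(CCCCCCCCCCCCCCCCc2cc(OC)cc(OC)c2OC#C)C1
A4 | alternative 2 | grevirobstol B ring B dimethyl ether (ring A phenol free) | Oc1cc2cc(c1)Oc1c(OC)cc(OC)cc1CCCCCCCCCCCCCCCC2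
A5 | alternative 3 | tosylmethyl isocyanide | Cc1ccc(cc1)S(=O)(=O)C[N+]#[C-]
A6 | alternative 3 | 1-[2-(bromomethyl)-4,6-dimethoxyphenoxy]-3-(14-bromotetradecyl)-5-methoxybenzene | COc1cc(CCCCCCCCCCCCCCBr)cc(c1)Oc1c(OC)cc(OC)cc1CBr
A7 | alternative 3 | 15'-oxogrevirobstol B trimethyl ether | COc1cc2cc(c1)Oc1c(OC)cc(OC)cc1CC(=O)CCCCCCCCCCCCCC2
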